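The cyclohexenone ring (C1 carbonyl, C2(Me)=C3, C4–OH, C5 side chain, C6) is opened at C1–C2 and C4–C5. This gives an (E)-4-silyloxybut-2-en-2-yllithium and a (2E)-dienoyl chloride that already carries the geranylgeranyl chain. In one flask the vinyllithium acylates the acid chloride (C1–C2). γ-Deprotonation of the resulting cross-conjugated dienone gives a 3-oxidohexatriene, whose disrotatory 6π-electrocyclization forges C4–C5 and sets the cis C4/C5 pair. The step exploits the fact that the C1 ketone, the C2=C3 alkene and C6 are the protonated form of a cyclohexa-1,3-dienolate. The racemic cis alcohol is then resolved with a lipase.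

Key step: step 7

Remark: compounds 14–16 are racemic and their SMILES show the (4S,5S) enantiomer to define the cis relative configuration; the lipase is assumed to acylate the enantiomer predicted by the usual size rule for secondary alcohols (large group = C5 with its side chain).

Step 1
Reactants: 1 (2E,6E,10E)-geranylgeraniol
Product: 2 (2E,6E,10E)-geranylgeranyl bromide
Conditions: PBr3 (0.4 equiv), Et2O, −10 °C; used crude
Reagents that add atoms: phosphorus tribromide, BrP(Br)Br
Why: Bromination of the primary allylic alcohol at low temperature should give the primary bromide without allylic transposition and with the (2E) olefin intact, as for geranyl and farnesyl bromide.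

Step 2
Reactants: 2 (2E,6E,10E)-geranylgeranyl bromide; 3 ethyl (E)-3-(4,4,5,5-tetramethyl-1,3,2-dioxaborolan-2-yl)acrylate
Product: 4 ethyl (2E,5E,9E,13E)-6,10,14,18-tetramethylnonadeca-2,5,9,13,17-pentaenoate
Conditions: Pd(PPh3)4 (5 mol %), K2CO3, THF/H2O, 40 °C
Reagents that add atoms: none
Why: Suzuki–Miyaura allyl–alkenyl coupling should proceed through a π-allylpalladium that couples at its unsubstituted terminus with retention of both olefin geometries, and the carbonate base is too weak to move the skipped diene into conjugation.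

Step 3
Reactants: 4 ethyl (2E,5E,9E,13E)-6,10,14,18-tetramethylnonadeca-2,5,9,13,17-pentaenoate
Product: 5 (2E,5E,9E,13E)-6,10,14,18-tetramethylnonadeca-2,5,9,13,17-pentaenoic acid
Conditions: LiOH·H2O, THF/H2O, 0 °C → rt; then 1 M HCl to pH 3
Reagents that add atoms: lithium hydroxide, [Li+].[OH-]
Why: Ester saponification; hydroxide at 0 °C should not deprotonate the doubly allylic C4 methylene, so the (2E)-enoate stays in place.

Step 4
Reactants: 5 (2E,5E,9E,13E)-6,10,14,18-tetramethylnonadeca-2,5,9,13,17-pentaenoic acid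
Product: 6 (2E,5E,9E,13E)-6,10,14,18-tetramethylnonadeca-2,5,9,13,17-pentaenoyl chloride
Conditions: 1-chloro-N,N,2-trimethylprop-1-en-1-amine, CH2Cl2, 0 °C → rt; volatiles removed in vacuo; used crude
Reagents that add atoms: 1-chloro-N,N,2-trimethylprop-1-en-1-amine, CC(C)=C(Cl)N(C)C
Why: Acid chloride formation with an α-chloroenamine is neutral and releases no HCl, so the trisubstituted olefins and the skipped diene should survive.

Step 5
Reactants: 7 but-2-yn-1-ol
Product: 9 (Z)-3-iodobut-2-en-1-ol, via sodium alkenylalanate 8 (not isolated)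
Conditions: NaAlH2(OCH2CH2OMe)2 (Red-Al), THF, 0 °C → rt; then I2, THF, −78 °C
Reagents that add atoms: iodine, II
Why: Hydroxyl-directed trans-hydroalumination of the propargylic alcohol places aluminium on C3 in a five-membered alanate, and iodinolysis with retention should give the (Z)-vinyl iodide.

Step 6
Reactants: 9 (Z)-3-iodobut-2-en-1-ol
Product: 10 tert-butyl{[(2Z)-3-iodobut-2-en-1-yl]oxy}dimethylsilane
Conditions: TBSCl, imidazole, CH2Cl2, rt
Reagents that add atoms: tert-butyldimethylsilyl chloride, CC(C)(C)[Si](C)(C)Cl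
Why: Standard silylation of the primary alcohol; the bulky non-chelating silyl ether later steers the C4 oxygen to the outside of the triene terminus.

Step 7
Reactants: 10 tert-butyl{[(2Z)-3-iodobut-2-en-1-yl]oxy}dimethylsilane; 6 (2E,5E,9E,13E)-6,10,14,18-tetramethylnonadeca-2,5,9,13,17-pentaenoyl chloride
Product: 15 rac-(4S,5S)-4-[(tert-butyldimethylsilyl)oxy]-2-methyl-5-[(2E,6E,10E)-3,7,11,15-tetramethylhexadeca-2,6,10,14-tetraen-1-yl]cyclohex-2-en-1-one, via vinyllithium 11 (not isolated), via cross-conjugated dienone 12 (not isolated), via lithium trienolate 13 (not isolated), via lithium cyclohexadienolate 14 (not isolated)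
Conditions: t-BuLi (2.0 equiv), Et2O, −78 °C; cannulated into 6 (1.0 equiv) in THF, −78 °C; then LiHMDS (1.05 equiv), −78 → 0 °C; AcOH, −78 °C
Reagents that add atoms: none
Why: I–Li exchange gives the configurationally stable (Z)-vinyllithium 11, which adds to acid chloride 6 and so forms C1–C2 in the cross-conjugated (2Z,5E)-dienone 12; LiHMDS then removes a C4 hydrogen, and the 3-oxidohexatriene 13 (C4=C3–C2=C1(OLi)–C6=C5) closes thermally to dienolate 14, which is protonated at C6 on quenching. The closest known reactions are the ketone synthesis from alkenyllithiums and acid chlorides and the base-induced cyclisation of divinyl ketones bearing γ-hydrogens to cyclohexenones (phorone to isophorone; oxyanion-accelerated hexatriene electrocyclisation). The six-membered ring closes by disrotatory 6π-electrocyclisation (formally a 6-endo-trig vinylogous Michael addition) that forms C4–C5. C4 and C5 arise together and only as a relative pair: OTBS on C4 and the side chain on C5 both sit outside on the (E)-configured triene termini, so disrotation should put them cis, the inside position at C4 being disfavoured by allylic strain. The step needs enolisation at C4 and not at C1′ of the side-chain arm; the C4 hydrogens lie syn to the lithium-coordinated carbonyl on the Z arm, the trienolate isomers can interconvert through HMDS-mediated proton transfer, and the C1′-derived trienolate would have to close through a Z terminus (CH2OTBS inside), which should be slow. Inverse addition at −78 °C should prevent double addition of 11.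

Step 8
Reactants: 15 rac-(4S,5S)-4-[(tert-butyldimethylsilyl)oxy]-2-methyl-5-geranylgeranylcyclohex-2-en-1-one
Product: 16 rac-(4S,5S)-4-hydroxy-2-methyl-5-geranylgeranylcyclohex-2-en-1-one
Conditions: HF·pyridine, pyridine, THF, 0 °C → rt
Reagents that add atoms: none
Why: Buffered fluoride desilylation; non-basic conditions should avoid γ-enolisation (C4 epimerisation) of the enone and leave the polyene untouched.

Step 9
Reactants: 16 rac-(4S,5S)-4-hydroxy-2-methyl-5-geranylgeranylcyclohex-2-en-1-one
Product: 17 (1S,6S)-3-methyl-4-oxo-6-[(2E,6E,10E)-3,7,11,15-tetramethylhexadeca-2,6,10,14-tetraen-1-yl]cyclohex-2-en-1-yl acetate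
Conditions: lipase PS (Burkholderia cepacia), vinyl acetate, MTBE, 30 °C, stopped at ca. 45 % conversion; chromatography
Reagents that add atoms: vinyl acetate, C=COC(C)=O
Why: Lipase-catalysed kinetic resolution by irreversible transesterification; with C5 and its side chain as the large group and C3 as the medium group, the (4S,5S) alcohol is the enantiomer expected to be acylated, which fixes the absolute configuration of both centres.

Step 10
Reactants: 17 (4S,5S)-acetate
Product: 18 (4S,5S)-4-hydroxy-2-methyl-5-[(2E,6E,10E)-3,7,11,15-tetramethylhexadeca-2,6,10,14-tetraen-1-yl]cyclohex-2-en-1-one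
Conditions: lipase PS, pH 7 phosphate buffer, acetone, 30 °C
Reagents that add atoms: none
Why: Enzymatic ester hydrolysis at neutral pH has the same enantiomer preference, so it should raise the enantiomeric purity while avoiding base at the γ-acyloxy enone.

Compound list
1 | (2E,6E,10E)-geranylgeraniol | CC(C)=CCC/C(C)=C/CC/C(C)=C/CC/C(C)=C/CO | starting material
2 | (2E,6E,10E)-geranylgeranyl bromide | CC(C)=CCC/C(C)=C/CC/C(C)=C/CC/C(C)=C/CBr | intermediate
3 | ethyl (E)-3-(4,4,5,5-tetramethyl-1,3,2-dioxaborolan-2-yl)acrylate | CCOC(=O)/C=C/B1OC(C)(C)C(C)(C)O1 | starting material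
4 | ethyl (2E,5E,9E,13E)-6,10,14,18-tetramethylnonadeca-2,5,9,13,17-pentaenoate | CC(C)=CCC/C(C)=C/CC/C(C)=C/CC/C(C)=C/C/C=C/C(=O)OCC | intermediate
5 | (2E,5E,9E,13E)-6,10,14,18-tetramethylnonadeca-2,5,9,13,17-pentaenoic acid | CC(C)=CCC/C(C)=C/CC/C(C)=C/CC/C(C)=C/C/C=C/C(=O)O | intermediate
6 | (2E,5E,9E,13E)-6,10,14,18-tetramethylnonadeca-2,5,9,13,17-pentaenoyl chloride | CC(C)=CCC/C(C)=C/CC/C(C)=C/CC/C(C)=C/C/C=C/C(Cl)=O | intermediate
7 | but-2-yn-1-ol | CC#CCO | starting material
8 | sodium 2,2-bis(2-methoxyethoxy)-3-methyl-2,5-dihydro-1,2-oxaluminol-2-uide (cyclic alkenylalanate) | CC1=CCO[Al-]1(OCCOC)OCCOC.[Na+] | intermediate (not isolated)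
9 | (Z)-3-iodobut-2-en-1-ol | C/C(I)=C/CO | intermediate
10 | tert-butyl{[(2Z)-3-iodobut-2-en-1-yl]oxy}dimethylsilane | C/C(I)=C/CO[Si](C)(C)C(C)(C)C | intermediate
11 | (E)-4-[(tert-butyldimethylsilyl)oxy]but-2-en-2-yllithium | C/C([Li])=C/CO[Si](C)(C)C(C)(C)C | intermediate (not isolated)
12 | (2Z,5E,8E,12E,16E)-1-[(tert-butyldimethylsilyl)oxy]-3,9,13,17,21-pentamethyldocosa-2,5,8,12,16,20-hexaen-4-one | CC(C)=CCC/C(C)=C/CC/C(C)=C/CC/C(C)=C/C/C=C/C(=O)/C(C)=C\CO[Si](C)(C)C(C)(C)C | intermediate (not isolated)
13 | lithium trienolate of 12 (C4=C3–C2=C1(OLi)–C6=C5, OTBS and side chain outside) | CC(C)=CCC/C(C)=C/CC/C(C)=C/CC/C(C)=C/C/C=C/C([O-])=C(C)\C=C\O[Si](C)(C)C(C)(C)C.[Li+] | intermediate (not isolated)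
14 | rac-lithium cis-3-[(tert-butyldimethylsilyl)oxy]-4-geranylgeranyl-6-methylcyclohexa-1,5-dien-1-olate | CC(C)=CCC/C(C)=C/CC/C(C)=C/CC/C(C)=C/C[C@H]1C=C([O-])C(C)=C[C@H]1O[Si](C)(C)C(C)(C)C.[Li+] | intermediate (not isolated)
15 | rac-(4S,5S)-4-[(tert-butyldimethylsilyl)oxy]-2-methyl-5-geranylgeranylcyclohex-2-en-1-one | CC(C)=CCC/C(C)=C/CC/C(C)=C/CC/C(C)=C/C[C@H]1CC(=O)C(C)=C[C@H]1O[Si](C)(C)C(C)(C)C | intermediate
16 | rac-(4S,5S)-4-hydroxy-2-methyl-5-geranylgeranylcyclohex-2-en-1-one | CC(C)=CCC/C(C)=C/CC/C(C)=C/CC/C(C)=C/C[C@H]1CC(=O)C(C)=C[C@H]1O | intermediate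
17 | (1S,6S)-3-methyl-4-oxo-6-geranylgeranylcyclohex-2-en-1-yl acetate | CC(C)=CCC/C(C)=C/CC/C(C)=C/CC/C(C)=C/C[C@H]1CC(=O)C(C)=C[C@H]1OC(C)=O | intermediate
18 | (4S,5S)-4-hydroxy-2-methyl-5-[(2E,6E,10E)-3,7,11,15-tetramethylhexadeca-2,6,10,14-tetraen-1-yl]cyclohex-2-en-1-one | CC(C)=CCC/C(C)=C/CC/C(C)=C/CC/C(C)=C/C[C@H]1CC(=O)C(C)=C[C@H]1O | target

Total step count: 10. Longest linear sequence: 8 steps (1, 2, 3, 4, 7, 8, 9, 10).

Steps most likely to fail

1. Step 7. Proton abstraction may occur at C1′ of the side-chain arm instead of C4, leading to double-bond migration in the skipped diene; the vinyllithium may add twice; or the trienolate geometries may interconvert too slowly for closure. The fallback sets out from bromide 2 and comes back at alcohol 16. Commercial 4-methoxy-3-methylphenol would be oxidised with PhI(OAc)2 in MeOH to 4,4-dimethoxy-3-methylcyclohexa-2,5-dien-1-one F1. Hydrogenation of the unsubstituted enone double bond (H2, RhCl(PPh3)3) would give 4,4-dimethoxy-3-methylcyclohex-2-en-1-one F2. Kinetic α′-deprotonation (LDA, THF, −78 °C) and alkylation with 2 would give rac-6-geranylgeranyl-4,4-dimethoxy-3-methylcyclohex-2-en-1-one F3. L-Selectride would deliver hydride anti to the neighbouring side chain and give the cis alcohol rac-(1S,6S)-6-geranylgeranyl-4,4-dimethoxy-3-methylcyclohex-2-en-1-ol F4. Mild ketal hydrolysis (PPTS, wet acetone) would then unveil the C1 ketone and give 16.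

2. Step 9. The enzyme may discriminate poorly between the enantiomers, or acyl transfer to the hindered C4 hydroxyl may be too slow. The fallback sets out from 16 and comes back at 18. Esterification with (S)-2-methoxy-2-phenylacetic acid (EDC, cat. DMAP, CH2Cl2, 0 °C) would give the diastereomeric esters (4S,5S)-O-methylmandelate F5 and (4R,5R)-O-methylmandelate F6. After chromatographic separation, methanolysis of F5 (K2CO3, MeOH, 0 °C) would give 18.

3. Step 4. During acyl activation the C2=C3 bond may migrate into conjugation with the C5=C6 olefin, or a vinylketene may form by loss of HCl. The fallback sets out from ester 4 and comes back at dienone 12 and then 15. Ester 4 would be converted with MeNH(OMe)·HCl and i-PrMgCl (THF, −20 °C) into the N-methoxy-N-methylamide F7. Addition of vinyllithium 11 and aqueous work-up would give dienone 12 as an isolated compound, and LiHMDS (THF, −78 → 0 °C) would then close it to 15.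

Further compounds
F1 | step 7 | 4,4-dimethoxy-3-methylcyclohexa-2,5-dien-1-one | COC1(OC)C=CC(=O)C=C1C
F2 | step 7 | 4,4-dimethoxy-3-methylcyclohex-2-en-1-one | COC1(OC)CCC(=O)C=C1C
F3 | step 7 | rac-6-geranylgeranyl-4,4-dimethoxy-3-methylcyclohex-2-en-1-one | CC(C)=CCC/C(C)=C/CC/C(C)=C/CC/C(C)=C/CC1CC(OC)(OC)C(C)=CC1=O
F4 | step 7 | rac-(1S,6S)-6-geranylgeranyl-4,4-dimethoxy-3-methylcyclohex-2-en-1-ol | CC(C)=CCC/C(C)=C/CC/C(C)=C/CC/C(C)=C/C[C@H]1CC(OC)(OC)C(C)=C[C@H]1O
F5 | step 9 | (1S,6S)-3-methyl-4-oxo-6-geranylgeranylcyclohex-2-en-1-yl (S)-2-methoxy-2-phenylacetate | CC(C)=CCC/C(C)=C/CC/C(C)=C/CC/C(C)=C/C[C@H]1CC(=O)C(C)=C[C@H]1OC(=O)[C@@H](OC)c1ccccc1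
F6 | step 9 | (1R,6R)-3-methyl-4-oxo-6-geranylgeranylcyclohex-2-en-1-yl (S)-2-methoxy-2-phenylacetate | CC(C)=CCC/C(C)=C/CC/C(C)=C/CC/C(C)=C/C[C@@H]1CC(=O)C(C)=C[C@@H]1OC(=O)[C@@H](OC)c1ccccc1
F7 | step 4 | (2E,5E,9E,13E)-N-methoxy-N,6,10,14,18-pentamethylnonadeca-2,5,9,13,17-pentaenamide | CC(C)=CCC/C(C)=C/CC/C(C)=C/CC/C(C)=C/C/C=C/C(=O)N(C)OC
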